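The route rests on taking both ring B prenyl groups off carbon and hanging them on oxygen. C2' lies next to oxygen-bearing C3' and C6' next to oxygen-bearing C5', and the C1'–C4' axis makes the two halves of the 5-(benzofuran-2-yl)resorcinol equivalent. One heating of the bis(1,1-dimethylallyl) ether 12 should therefore forge the C2'–CH2 and C6'–CH2 bonds by two [3,3] shifts, each turning a tertiary allyl ether into a linear prenyl group and a free phenol. Precursor 12 is assembled from silyl-protected benzofuran-6-ol and 5-bromoresorcinol by Suzuki coupling, copper-catalysed propargylation and semi-hydrogenation; monomethylation and desilylation finish the synthesis.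

Key step: step 6

Remark: ring B is numbered C1' (bonded to C2 of the benzofuran) to C6'. The target has no stereocentre, and both alkenes carry two identical methyl groups, so no configuration has to be set.

Step 1
Reactants: 1 benzofuran-6-ol
Product: 2 6-(triisopropylsilyloxy)benzofuran
Conditions: TIPSCl, imidazole, DMF, 0 °C to rt
Reagents that add atoms: chlorotriisopropylsilane, CC(C)[Si](Cl)(C(C)C)C(C)C
Why: Imidazole-mediated O-silylation (silyl ether protection) of the only hydroxyl should be clean, and the bulky triisopropylsilyl ether is chosen because it should withstand n-BuLi at −78 °C, aqueous phosphate, DBU and the later heating, yet leave with buffered fluoride.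

Step 2
Reactants: 2 6-(triisopropylsilyloxy)benzofuran
Product: 5 6-(triisopropylsilyloxy)-2-(4,4,5,5-tetramethyl-1,3,2-dioxaborolan-2-yl)benzofuran, via 2-lithio-6-(triisopropylsilyloxy)benzofuran 3 (not isolated), via lithium isopropoxy borate complex 4 (not isolated)
Conditions: n-BuLi, THF, −78 °C; then iPrOBpin, −78 °C to rt; aq. NH4Cl
Reagents that add atoms: 2-isopropoxy-4,4,5,5-tetramethyl-1,3,2-dioxaborolane, CC(C)OB1OC(C)(C)C(C)(C)O1
Why: Lithiation–borylation: C2–H, alpha to the ring oxygen, is the most acidic C–H of a benzofuran, and the hindered silyloxy group is a poor director for lithiation at C5 or C7, so the boron should enter at C2 only.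

Step 3
Reactants: 5 6-(triisopropylsilyloxy)-2-(4,4,5,5-tetramethyl-1,3,2-dioxaborolan-2-yl)benzofuran; 6 5-bromobenzene-1,3-diol
Product: 7 5-[6-(triisopropylsilyloxy)benzofuran-2-yl]benzene-1,3-diol
Conditions: Pd(OAc)2 (cat.), SPhos, K3PO4, 1,4-dioxane/H2O, 60 °C
Reagents that add atoms: none
Why: Suzuki–Miyaura cross-coupling tolerates the free phenols, and the bulky, electron-rich biaryl phosphine should speed oxidative addition into the electron-rich bromide so that coupling outruns protodeboronation at a temperature mild enough for the silyl ether.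

Step 4
Reactants: 7 5-[6-(triisopropylsilyloxy)benzofuran-2-yl]benzene-1,3-diol; 8 3-chloro-3-methylbut-1-yne
Product: 10 2-[3,5-bis(2-methylbut-3-yn-2-yloxy)phenyl]-6-(triisopropylsilyloxy)benzofuran, via mono-propargyl ether 9 (not isolated)
Conditions: 8 (2.5 equiv in total), DBU (3 equiv), CuCl2 (cat.), MeCN, 0 °C
Reagents that add atoms: 3-chloro-3-methylbut-1-yne, CC(C)(Cl)C#C
Why: Copper-catalysed O-alkylation of phenols with a tertiary propargylic chloride (propargylic substitution through a copper acetylide-derived electrophile) is the standard entry to aryl 1,1-dimethylpropargyl ethers, and since only the two ring B hydroxyls are free, the first equivalent of 8 should give mono-ether 9 and the second equivalent should alkylate the remaining hydroxyl of 9 to give 10.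

Step 5
Reactants: 10 2-[3,5-bis(2-methylbut-3-yn-2-yloxy)phenyl]-6-(triisopropylsilyloxy)benzofuran
Product: 12 2-[3,5-bis(2-methylbut-3-en-2-yloxy)phenyl]-6-(triisopropylsilyloxy)benzofuran, via half-reduced enyne ether 11 (not isolated)
Conditions: H2 (1 atm), Pd/CaCO3 poisoned with Pb(OAc)2, quinoline, EtOAc, rt
Reagents that add atoms: none
Why: Lindlar-type semi-hydrogenation over lead-poisoned palladium with quinoline should reduce both terminal alkynes to vinyl groups and stop there, leaving the benzofuran, the aryl ethers and the silyl ether untouched.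

Step 6
Reactants: 12 2-[3,5-bis(2-methylbut-3-en-2-yloxy)phenyl]-6-(triisopropylsilyloxy)benzofuran
Product: 16 5-[6-(triisopropylsilyloxy)benzofuran-2-yl]-4,6-bis(3-methylbut-2-enyl)benzene-1,3-diol, via first ortho-dienone 13 (not isolated), via monoprenyl phenol 14 (not isolated), via second ortho-dienone 15 (not isolated)
Conditions: PhNEt2 (degassed), 150 °C, sealed tube, Ar
Reagents that add atoms: none
Why: Each aryl 1,1-dimethylallyl ether should undergo a concerted suprafacial [3,3] shift through a chair-like six-membered transition state, in which the terminal CH2 of the allyl unit bonds to the ortho ring carbon while the O–C(CH3)2 bond breaks, giving ortho-dienones 13 and 15 that enolise at once to phenols 14 and 16; this is the aromatic Claisen rearrangement, the classical indirect ortho-C-prenylation of phenols. No ring is closed and no stereocentre remains, because the sp3 ring carbons of the dienones become planar again on tautomerisation. The selectivity needed is positional: both shifts must end at C2' and C6' and not at C4'. This is expected because each migrating ether has the other ring B oxygen meta to it, a donor that raises electron density para to itself (at C2' or C6'), and because C4' is wedged between two oxygen substituents. The geminal methyl groups lower the barrier, so the shifts should run near 150 °C, and the basic amine solvent should suppress acid-induced chroman formation and loss of isoprene. The flanking benzofuranyl group is the opposing steric factor, so a C4'-prenyl isomer is the by-product to look for.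

Step 7
Reactants: 16 5-[6-(triisopropylsilyloxy)benzofuran-2-yl]-4,6-bis(3-methylbut-2-enyl)benzene-1,3-diol
Product: 17 5-methoxy-2,4-bis(3-methylbut-2-enyl)-3-[6-(triisopropylsilyloxy)benzofuran-2-yl]phenol
Conditions: MeI (1.0 equiv), K2CO3 (1.0 equiv), acetone, rt
Reagents that add atoms: iodomethane, CI
Why: Williamson O-methylation of a diol whose two hydroxyls are interchanged by the C1'–C4' axis can give only one mono-ether, so limiting the electrophile should give mainly 17 beside recoverable diol 16 and some dimethyl ether, while carbonate in acetone at room temperature should spare the aryl silyl ether.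

Step 8
Reactants: 17 5-methoxy-2,4-bis(3-methylbut-2-enyl)-3-[6-(triisopropylsilyloxy)benzofuran-2-yl]phenol
Product: 18 2-[3-hydroxy-5-methoxy-2,6-bis(3-methylbut-2-enyl)phenyl]benzofuran-6-ol
Conditions: Bu4NF, AcOH, THF, 0 °C to rt
Reagents that add atoms: none
Why: Fluoride-induced desilylation of the aryl silyl ether, buffered with acetic acid so that neither strong base nor strong acid meets the ortho-prenyl phenols, should release the target without chroman formation.

Compound list
1 | benzofuran-6-ol | Oc1ccc2ccoc2c1 | starting material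
2 | 6-(triisopropylsilyloxy)benzofuran | CC(C)[Si](Oc1ccc2ccoc2c1)(C(C)C)C(C)C | intermediate
3 | 2-lithio-6-(triisopropylsilyloxy)benzofuran | [Li]c1cc2ccc(O[Si](C(C)C)(C(C)C)C(C)C)cc2o1 | intermediate (not isolated)
4 | lithium isopropoxy(pinacolato)[6-(triisopropylsilyloxy)benzofuran-2-yl]borate | [Li+].CC(C)O[B-]1(c2cc3ccc(O[Si](C(C)C)(C(C)C)C(C)C)cc3o2)OC(C)(C)C(C)(C)O1 | intermediate (not isolated)
5 | 6-(triisopropylsilyloxy)-2-(4,4,5,5-tetramethyl-1,3,2-dioxaborolan-2-yl)benzofuran | CC(C)[Si](Oc1ccc2cc(B3OC(C)(C)C(C)(C)O3)oc2c1)(C(C)C)C(C)C | intermediate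
6 | 5-bromobenzene-1,3-diol | Oc1cc(O)cc(Br)c1 | starting material
7 | 5-[6-(triisopropylsilyloxy)benzofuran-2-yl]benzene-1,3-diol | Oc1cc(O)cc(-c2cc3ccc(O[Si](C(C)C)(C(C)C)C(C)C)cc3o2)c1 | intermediate
8 | 3-chloro-3-methylbut-1-yne | CC(C)(Cl)C#C | starting material
9 | 3-(2-methylbut-3-yn-2-yloxy)-5-[6-(triisopropylsilyloxy)benzofuran-2-yl]phenol | C#CC(C)(C)Oc1cc(O)cc(-c2cc3ccc(O[Si](C(C)C)(C(C)C)C(C)C)cc3o2)c1 | intermediate (not isolated)
10 | 2-[3,5-bis(2-methylbut-3-yn-2-yloxy)phenyl]-6-(triisopropylsilyloxy)benzofuran | C#CC(C)(C)Oc1cc(OC(C)(C)C#C)cc(-c2cc3ccc(O[Si](C(C)C)(C(C)C)C(C)C)cc3o2)c1 | intermediate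
11 | 2-[3-(2-methylbut-3-en-2-yloxy)-5-(2-methylbut-3-yn-2-yloxy)phenyl]-6-(triisopropylsilyloxy)benzofuran | C=CC(C)(C)Oc1cc(OC(C)(C)C#C)cc(-c2cc3ccc(O[Si](C(C)C)(C(C)C)C(C)C)cc3o2)c1 | intermediate (not isolated)
12 | 2-[3,5-bis(2-methylbut-3-en-2-yloxy)phenyl]-6-(triisopropylsilyloxy)benzofuran | C=CC(C)(C)Oc1cc(OC(C)(C)C=C)cc(-c2cc3ccc(O[Si](C(C)C)(C(C)C)C(C)C)cc3o2)c1 | intermediate
13 | 3-(2-methylbut-3-en-2-yloxy)-6-(3-methylbut-2-enyl)-5-[6-(triisopropylsilyloxy)benzofuran-2-yl]cyclohexa-2,4-dien-1-one (racemic, transient) | CC(C)=CCC1C(=O)C=C(OC(C)(C)C=C)C=C1-c2cc3ccc(O[Si](C(C)C)(C(C)C)C(C)C)cc3o2 | intermediate (not isolated)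
14 | 5-(2-methylbut-3-en-2-yloxy)-2-(3-methylbut-2-enyl)-3-[6-(triisopropylsilyloxy)benzofuran-2-yl]phenol | CC(C)=CCc1c(O)cc(OC(C)(C)C=C)cc1-c1cc2ccc(O[Si](C(C)C)(C(C)C)C(C)C)cc2o1 | intermediate (not isolated)
15 | 3-hydroxy-4,6-bis(3-methylbut-2-enyl)-5-[6-(triisopropylsilyloxy)benzofuran-2-yl]cyclohexa-2,4-dien-1-one (racemic, transient) | CC(C)=CCC1C(=O)C=C(O)C(CC=C(C)C)=C1-c2cc3ccc(O[Si](C(C)C)(C(C)C)C(C)C)cc3o2 | intermediate (not isolated)
16 | 5-[6-(triisopropylsilyloxy)benzofuran-2-yl]-4,6-bis(3-methylbut-2-enyl)benzene-1,3-diol | CC(C)=CCc1c(O)cc(O)c(CC=C(C)C)c1-c1cc2ccc(O[Si](C(C)C)(C(C)C)C(C)C)cc2o1 | intermediate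
17 | 5-methoxy-2,4-bis(3-methylbut-2-enyl)-3-[6-(triisopropylsilyloxy)benzofuran-2-yl]phenol | COc1cc(O)c(CC=C(C)C)c(-c2cc3ccc(O[Si](C(C)C)(C(C)C)C(C)C)cc3o2)c1CC=C(C)C | intermediate
18 | 2-[3-hydroxy-5-methoxy-2,6-bis(3-methylbut-2-enyl)phenyl]benzofuran-6-ol | COc1cc(O)c(CC=C(C)C)c(-c2cc3ccc(O)cc3o2)c1CC=C(C)C | target

Total step count: 8. Longest linear sequence: 8 steps (1 to 18).

Steps most likely to fail

1. Step 6. One or both allyl units may migrate to C4' between the oxygens instead of to C2'/C6', and the tertiary ethers may fragment with loss of isoprene before they rearrange. The fallback performs the two shifts before the biaryl bond exists, so that a small, inductively withdrawing bromine instead of the benzofuranyl group neighbours the migration termini. It sets out from 6 and 8. Copper-catalysed propargylation of both hydroxyls with two equivalents of 8 (DBU, CuCl2, MeCN, 0 °C) would give 1-bromo-3,5-bis(2-methylbut-3-yn-2-yloxy)benzene F1. Semi-hydrogenation over Pd/CaCO3 poisoned with Pb(OAc)2 would give 1-bromo-3,5-bis(2-methylbut-3-en-2-yloxy)benzene F2. Heating in PhNEt2 would give 5-bromo-4,6-bis(3-methylbut-2-enyl)benzene-1,3-diol F3, a meta electron-withdrawing substituent being known to steer allyl migration toward the carbon beside it. Suzuki coupling of F3 with boronate 5 (Pd(OAc)2, SPhos, K3PO4, dioxane/H2O) comes back to the route at 16.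

2. Step 7. The second hydroxyl reacts at a rate similar to the first, so over-methylation competes and the mono-ether forms only statistically. The fallback methylates exhaustively and then removes one methyl group selectively. It sets out from 16. Excess MeI and K2CO3 in refluxing acetone would give 2-[3,5-dimethoxy-2,6-bis(3-methylbut-2-enyl)phenyl]-6-(triisopropylsilyloxy)benzofuran F4. Bu4NF in THF would give 2-[3,5-dimethoxy-2,6-bis(3-methylbut-2-enyl)phenyl]benzofuran-6-ol F5. Excess NaSEt in degassed DMF at 130 °C should cleave one methyl ether only, because the phenoxide formed on ring B deactivates the second, and comes back to the route at target 18.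

3. Step 3. Protodeboronation of the 2-benzofuranyl boronate and partial loss of the silyl ether under warm aqueous base may erode the coupling. The fallback is a base-free and water-free Stille coupling. It sets out from 2. C2-lithiation (n-BuLi, THF, −78 °C) and quenching with Bu3SnCl would give tributyl[6-(triisopropylsilyloxy)benzofuran-2-yl]stannane F6. Coupling of F6 with 6 (Pd(PPh3)4, toluene, 100 °C) comes back to the route at 7.

Further compounds
F1 | step 6 | 1-bromo-3,5-bis(2-methylbut-3-yn-2-yloxy)benzene | C#CC(C)(C)Oc1cc(Br)cc(OC(C)(C)C#C)c1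
F2 | step 6 | 1-bromo-3,5-bis(2-methylbut-3-en-2-yloxy)benzene | C=CC(C)(C)Oc1cc(Br)cc(OC(C)(C)C=C)c1
F3 | step 6 | 5-bromo-4,6-bis(3-methylbut-2-enyl)benzene-1,3-diol | CC(C)=CCc1c(O)cc(O)c(CC=C(C)C)c1Br
F4 | step 7 | 2-[3,5-dimethoxy-2,6-bis(3-methylbut-2-enyl)phenyl]-6-(triisopropylsilyloxy)benzofuran | COc1cc(OC)c(CC=C(C)C)c(-c2cc3ccc(O[Si](C(C)C)(C(C)C)C(C)C)cc3o2)c1CC=C(C)C
F5 | step 7 | 2-[3,5-dimethoxy-2,6-bis(3-methylbut-2-enyl)phenyl]benzofuran-6-ol | COc1cc(OC)c(CC=C(C)C)c(-c2cc3ccc(O)cc3o2)c1CC=C(C)C
F6 | step 3 | tributyl[6-(triisopropylsilyloxy)benzofuran-2-yl]stannane | CCCC[Sn](CCCC)(CCCC)c1cc2ccc(O[Si](C(C)C)(C(C)C)C(C)C)cc2o1
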